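(The earlier runs and the new flask were computed for substances that don't exist, and the scatter is random.)

The target read 7.0 % in the red run at 12.0 min, beside 59.0 % of over-reaction product, so I counted what these two readings and the starting material gone had cost in gas.

in all of them: gas phase 0.65 mM (held)

| flask | starting material | catalyst | remark | time |
|---|---|---|---|---|
| red | 10 mM | 5 µM | run made earlier |  |
| blue | 10 mM | 20 µM | run made earlier |  |
| violet | 15 mM | 10 µM | run made earlier |  |
| flask | 10 mM | 10 µM |  | 12 min |

| run | time / min | target / % | isomer of the product / % | starting material / % | over-reaction product / % |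
|---|---|---|---|---|---|
| red | 1.00 | 9.1 | 0.8 | 91.7 | 2.9 |
| red | 3.00 | 8.9 | 4.7 | 74.9 | 11.2 |
| red | 5.00 | 11.4 | 9.7 | 57.8 | 21.2 |
| red | 8.00 | 8.1 | 11.7 | 42.9 | 38.1 |
| red | 12.0 | 7.0 | 11.0 | 24.4 | 59.0 |
| red | 15.0 | 2.7 | 11.1 | 13.3 | 67.9 |
| blue | 1.00 | 7.5 | 4.6 | 81.3 | 4.0 |
| blue | 2.00 | 8.8 | 9.6 | 65.2 | 15.2 |
| blue | 3.00 | 8.3 | 13.9 | 50.9 | 26.6 |
| blue | 5.00 | 7.6 | 14.5 | 28.6 | 48.7 |
| blue | 8.00 | 3.2 | 10.2 | 9.9 | 78.6 |
| blue | 15.0 | 0 | 1.0 | 0.2 | 97.6 |
| violet | 1.33 | 7.4 | 2.3 | 86.6 | 4.0 |
| violet | 4.00 | 8.1 | 11.5 | 58.3 | 20.8 |
| violet | 6.00 | 10.2 | 13.2 | 44.1 | 32.1 |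
| violet | 10.0 | 5.7 | 14.9 | 21.7 | 60.3 |
| violet | 15.0 | 1.2 | 7.6 | 7.2 | 82.3 |

(each reading ± 1 percentage point)

- at the start none of the gas phase is in solution

- where most of what was charged as starting material, at 12 min is found (starting material / isomer of the product / target / over-reaction product)
- the largest share itself, whichever of these holds it, in percent of the starting material charged

Solution holds 0.65 mM of gas at saturation against 10 mM of starting material, so I balanced dissolved gas as a small pool refilled throughout, not as a charge that runs out; starting material, which gets no refill, is the limiting reagent. I assumed one portion per starting material consumed and a second per over-reaction product formed: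

gas uptake = charge × (whole charge − starting material left + over-reaction product) / time

I took catalyst first. By hand, a factor of 4.00 in catalyst would give the same factor in uptake. But red took up 1.12 mM min⁻¹ over 12.0 min, and blue 2.40 mM min⁻¹ over 5.00 min, a factor of 2.14. So:

√(blue uptake / red uptake) = 1.46, the gain per doubling of catalyst

Time came next. With half of blue's catalyst, the flask's 12 min should match blue at 8.22 min. Blue's nearest reading, at 8.00 min, shows 78.6 % of over-reaction product, and I committed to that.

Charge came last. By hand, a larger charge shares the same gas and lags; violet, with the flask's catalyst, reads 60.3 % at 10.0 min and 82.3 % at 15.0 min.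

The forecast said over-reaction product, at 76 %, since “rate scales roughly with the square root of catalyst”; my reading stood higher than its number.

The flask gives over-reaction product, at 79.9 %.

    dissolved gas + catalyst + target → catalyst + over-reaction product (k = 4.10 × 10⁶ M⁻² s⁻¹)
    target + catalyst ⇌ isomer of the product + catalyst, rate k2*[catalyst]*[target] forward; the back reaction follows from the equilibrium constant (K = 1.80, k = 940 M⁻¹ s⁻¹)
    starting material + dissolved gas + catalyst → catalyst + target (k = 8.70 × 10⁵ M⁻² s⁻¹)
    gas phase ⇌ dissolved gas, rate k4*(csat - [dissolved gas]) (kL = 0.100 s⁻¹)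

At 4.53 min in the flask, making target used 1.1 times the dissolved gas that over-reaction used. At 12.0 min, target was made at 0.847 of the rate at which it was used, with dissolved gas at 0.542 mM.

The forecast's choice would fall if a run put another species in front, so I tried the neighbour with 2.50 µM of catalyst. Having half of red's catalyst, it should match red at 8.22 min, whose nearest reading, at 8.00 min, shows 42.9 % of starting material and 38.1 % of over-reaction product. It gives 44.6 % and 35.7 %, with starting material in front.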